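**Retrosynthetic overview**
1. Last bond: acylation of the secondary hydroxyl of cis-diol 18 with (3S)-3-methylpentanoic acid 19.
2. Diol 18 comes from α-face OsO4 dihydroxylation of dienone 17; 17 comes from aldol condensation of trans-decalone 13 with acetone 14.
3. Decalone 13 comes from enone 8 by 1,2-reduction and reductive 1,3-transposition (sets the trans ring fusion); the ring B ketone travels as a silyl enol ether.
4. Key step: 8 comes from hydrindenedione 4 by one-carbon ring expansion of the cyclopentanone, a 1,2-shift of the quaternary carbon onto a magnesium carbenoid carbon.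
5. Ring order: five-membered ring (from 1), then ring A by amino-acid-mediated Robinson annulation with 2 (sets the quaternary centre), then ring B by 5→6 expansion.

Assumption: (3S)-3-methylpentanoic acid 19 is bought as the single enantiomer; all other inputs are bulk chemicals.

**Route**

Step 1
Reactants: 1 2-methylcyclopentane-1,3-dione; 2 ethyl vinyl ketone (pent-1-en-3-one)
Product: 4 (7aS)-4,7a-dimethyl-2,3,7,7a-tetrahydro-1H-indene-1,5(6H)-dione, via triketone 3 (not isolated)
Conditions: Et3N (cat.), MeCN, rt; then L-phenylalanine, (1S)-(+)-10-camphorsulfonic acid, 30 → 70 °C; recrystallise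
Reagents that add atoms: none
Why: Michael addition gives triketone 3, and the L-phenylalanine-mediated enantiogroup-selective intramolecular aldol condensation (Hajos–Parrish–Eder–Sauer–Wiechert variant of the Robinson annulation) closes ring A and sets the quaternary methyl centre as S, as known for L-amino acids with this class of triketone.

Step 2
Reactants: 4 (7aS)-4,7a-dimethyl-2,3,7,7a-tetrahydro-1H-indene-1,5(6H)-dione
Product: 8 (4aR)-1,4a-dimethyl-6-[(triisopropylsilyl)oxy]-4,4a,7,8-tetrahydronaphthalen-2(3H)-one, via lithium carbinolate 5 (not isolated), via magnesium carbenoid 6 (not isolated), via magnesium enolate 7 (not isolated)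
Conditions: CH2Br2, lithium 2,2,6,6-tetramethylpiperidide, THF, −90 °C; iPrMgCl·LiCl, −78 → −20 °C; TIPSOTf, −78 → 0 °C
Reagents that add atoms: dibromomethane BrCBr; triisopropylsilyl trifluoromethanesulfonate CC(C)[Si](C(C)C)(C(C)C)OS(=O)(=O)C(F)(F)F
Why: Proposed new method: a one-flask carbenoid homologation run with a free enone in the molecule, in which LiCHBr2 adds to the more electrophilic saturated cyclopentanone anti to the angular methyl, Br–Mg exchange with iPrMgCl·LiCl at −78 °C (expected to be far faster than Grignard addition to the hindered tetrasubstituted enone) gives a β-oxido magnesium carbenoid, the electron-rich quaternary carbon makes a 1,2-shift with retention onto the carbenoid carbon as bromide leaves (semipinacol-type ring expansion, the more substituted carbon migrating as in lithium β-oxido carbenoids), and the regiodefined magnesium enolate is silylated on oxygen so the new ring B ketone leaves the flask masked; the closest known reaction types are the CH2Br2/lithium amide then n-BuLi β-oxido carbenoid ring enlargement of cycloalkanones and magnesium β-oxido carbenoid ring expansions of α-chloro sulfoxide adducts, and to my knowledge neither has been run with an enone present, on an α-quaternary hydrindanone, or with silyl capture of the enolate.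

Step 3
Reactants: 8 (4aR)-1,4a-dimethyl-6-[(triisopropylsilyl)oxy]-4,4a,7,8-tetrahydronaphthalen-2(3H)-one
Product: 9 (2S,4aR)-1,4a-dimethyl-6-[(triisopropylsilyl)oxy]-2,3,4,4a,7,8-hexahydronaphthalen-2-ol
Conditions: NaBH4, CeCl3·7H2O, MeOH/THF, −78 °C
Reagents that add atoms: none
Why: Luche 1,2-reduction; hydride adds axially from the face opposite the angular methyl, giving the pseudo-equatorial alcohol cis to that methyl (2S) as with steroidal 4-en-3-ones, and the silyl enol ether is inert.

Step 4
Reactants: 9 (2S,4aR)-1,4a-dimethyl-6-[(triisopropylsilyl)oxy]-2,3,4,4a,7,8-hexahydronaphthalen-2-ol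
Product: 13 (4aR,8aR)-5,8a-dimethyl-3,4,4a,7,8,8a-hexahydronaphthalen-2(1H)-one, via sulfonylhydrazine 10 (not isolated), via allylic diazene 11 (not isolated), via silyl enol ether 12 (not isolated)
Conditions: 2-nitrobenzenesulfonylhydrazide (NBSH), PPh3, DEAD, N-methylmorpholine, −30 °C → rt; then HF·pyridine, THF, 0 °C
Reagents that add atoms: none
Why: Myers reductive 1,3-transposition; Mitsunobu displacement by NBSH inverts the carbinol carbon, loss of sulfinic acid gives the allylic diazene on the face opposite the angular methyl, and its retro-ene loss of N2 delivers hydrogen to the ring-fusion carbon on that same face, setting the trans ring fusion (4aR) and the trisubstituted olefin; HF then cleaves the silyl enol ether to the ketone.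

Step 5
Reactants: 13 (4aR,8aR)-5,8a-dimethyl-3,4,4a,7,8,8a-hexahydronaphthalen-2(1H)-one; 14 acetone
Product: 17 (4aR,8aR)-5,8a-dimethyl-3-(propan-2-ylidene)-3,4,4a,7,8,8a-hexahydronaphthalen-2(1H)-one, via lithium aldolate 15 (not isolated), via tertiary mesylate 16 (not isolated)
Conditions: LiN(iPr)2, THF, −78 °C; acetone; MsCl, −78 → 0 °C; DBU, rt
Reagents that add atoms: none
Why: Directed aldol condensation; kinetic deprotonation occurs at the CH2 remote from the quaternary carbon (the other α-position is neopentylic, as in 2-keto-5α-steroids), the enolate adds to acetone, and in situ mesylation with E1cB elimination gives the conjugated tetrasubstituted isopropylidene ketone without creating a stereocentre.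

Step 6
Reactants: 17 (4aR,8aR)-5,8a-dimethyl-3-(propan-2-ylidene)-3,4,4a,7,8,8a-hexahydronaphthalen-2(1H)-one
Product: 18 (4aR,5S,6R,8aR)-5,6-dihydroxy-5,8a-dimethyl-3-(propan-2-ylidene)octahydronaphthalen-2(1H)-one
Conditions: OsO4 (2 mol %), NMO, acetone/H2O, rt
Reagents that add atoms: N-methylmorpholine N-oxide C[N+]1([O-])CCOCC1; water O
Why: Upjohn dihydroxylation; OsO4 adds suprafacially to the electron-rich trisubstituted olefin from the face opposite the axial angular methyl, setting both carbinol centres (5S,6R) as the cis-diol, while the electron-poor tetrasubstituted enone olefin does not react.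

Step 7
Reactants: 18 (4aR,5S,6R,8aR)-5,6-dihydroxy-5,8a-dimethyl-3-(propan-2-ylidene)octahydronaphthalen-2(1H)-one; 19 (3S)-3-methylpentanoic acid
Product: 20 (1S,2R,4aR,8aR)-1-hydroxy-1,4a-dimethyl-6-oxo-7-(propan-2-ylidene)decahydronaphthalen-2-yl (3S)-3-methylpentanoate
Conditions: DCC, DMAP (cat.), CH2Cl2, 0 °C → rt
Reagents that add atoms: none
Why: Steglich esterification; only the secondary hydroxyl is acylated because the tertiary one is inert under DCC/DMAP, and the acid stereocentre is β to the carbonyl so it cannot epimerise.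

**Compound list**
1 | 2-methylcyclopentane-1,3-dione | CC1C(=O)CCC1=O | starting material
2 | ethyl vinyl ketone (pent-1-en-3-one) | CCC(=O)C=C | starting material
3 | 2-methyl-2-(3-oxopentyl)cyclopentane-1,3-dione | CCC(=O)CCC1(C)C(=O)CCC1=O | intermediate
4 | (7aS)-4,7a-dimethyl-2,3,7,7a-tetrahydro-1H-indene-1,5(6H)-dione | O=C1CC[C@]2(C)C(=O)CCC2=C1C | intermediate
5 | lithium (1S,7aS)-1-(dibromomethyl)-4,7a-dimethyl-5-oxo-2,3,5,6,7,7a-hexahydro-1H-inden-1-olate (dibromomethyl trans to the angular methyl) | O=C1CC[C@]2(C)[C@]([O-])(C(Br)Br)CCC2=C1C.[Li+] | intermediate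
6 | lithium (1S,7aS)-1-[bromo(chloromagnesio)methyl]-4,7a-dimethyl-5-oxo-2,3,5,6,7,7a-hexahydro-1H-inden-1-olate (both epimers at the metalated carbon) | O=C1CC[C@]2(C)[C@]([O-])(C(Br)[Mg]Cl)CCC2=C1C.[Li+] | intermediate
7 | chloromagnesium (8aR)-5,8a-dimethyl-6-oxo-3,4,6,7,8,8a-hexahydronaphthalen-2-olate | O=C1CC[C@]2(C)C=C(O[Mg]Cl)CCC2=C1C | intermediate
8 | (4aR)-1,4a-dimethyl-6-[(triisopropylsilyl)oxy]-4,4a,7,8-tetrahydronaphthalen-2(3H)-one | O=C1CC[C@]2(C)C=C(O[Si](C(C)C)(C(C)C)C(C)C)CCC2=C1C | intermediate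
9 | (2S,4aR)-1,4a-dimethyl-6-[(triisopropylsilyl)oxy]-2,3,4,4a,7,8-hexahydronaphthalen-2-ol (hydroxyl cis to the angular methyl) | O[C@H]1CC[C@]2(C)C=C(O[Si](C(C)C)(C(C)C)C(C)C)CCC2=C1C | intermediate
10 | N-[(2R,4aR)-1,4a-dimethyl-6-[(triisopropylsilyl)oxy]-2,3,4,4a,7,8-hexahydronaphthalen-2-yl]-2-nitrobenzenesulfonohydrazide (alkylated on the sulfonamide nitrogen) | NN([C@@H]1CC[C@]2(C)C=C(O[Si](C(C)C)(C(C)C)C(C)C)CCC2=C1C)S(=O)(=O)c1ccccc1[N+](=O)[O-] | intermediate
11 | [(2R,4aR)-1,4a-dimethyl-6-[(triisopropylsilyl)oxy]-2,3,4,4a,7,8-hexahydronaphthalen-2-yl]diazene | N=N[C@@H]1CC[C@]2(C)C=C(O[Si](C(C)C)(C(C)C)C(C)C)CCC2=C1C | intermediate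
12 | triisopropyl{[(4aS,8aS)-5,8a-dimethyl-3,4,4a,7,8,8a-hexahydronaphthalen-2-yl]oxy}silane (trans-fused) | CC1=CCC[C@]2(C)C=C(O[Si](C(C)C)(C(C)C)C(C)C)CC[C@@H]12 | intermediate
13 | (4aR,8aR)-5,8a-dimethyl-3,4,4a,7,8,8a-hexahydronaphthalen-2(1H)-one (trans-fused) | CC1=CCC[C@]2(C)CC(=O)CC[C@@H]12 | intermediate
14 | acetone | CC(C)=O | starting material
15 | lithium alkoxide of (4aR,8aR)-3-(2-hydroxypropan-2-yl)-5,8a-dimethyl-3,4,4a,7,8,8a-hexahydronaphthalen-2(1H)-one (epimers at C3) | CC1=CCC[C@]2(C)CC(=O)C(C(C)(C)[O-])C[C@@H]12.[Li+] | intermediate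
16 | 2-[(4aR,8aR)-5,8a-dimethyl-2-oxo-1,2,3,4,4a,7,8,8a-octahydronaphthalen-3-yl]propan-2-yl methanesulfonate (epimers at C3) | CC1=CCC[C@]2(C)CC(=O)C(C(C)(C)OS(C)(=O)=O)C[C@@H]12 | intermediate
17 | (4aR,8aR)-5,8a-dimethyl-3-(propan-2-ylidene)-3,4,4a,7,8,8a-hexahydronaphthalen-2(1H)-one | CC1=CCC[C@]2(C)CC(=O)C(=C(C)C)C[C@@H]12 | intermediate
18 | (4aR,5S,6R,8aR)-5,6-dihydroxy-5,8a-dimethyl-3-(propan-2-ylidene)octahydronaphthalen-2(1H)-one (cis-diol, both hydroxyls trans to the angular methyl) | O[C@@H]1CC[C@]2(C)CC(=O)C(=C(C)C)C[C@H]2[C@]1(C)O | intermediate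
19 | (3S)-3-methylpentanoic acid | CC[C@H](C)CC(=O)O | starting material
20 | (1S,2R,4aR,8aR)-1-hydroxy-1,4a-dimethyl-6-oxo-7-(propan-2-ylidene)decahydronaphthalen-2-yl (3S)-3-methylpentanoate | CC[C@H](C)CC(=O)O[C@@H]1CC[C@]2(C)CC(=O)C(=C(C)C)C[C@H]2[C@]1(C)O | target

**Step count and risks**
Total step count: 7. Longest linear sequence: 7 steps (1 and 2 to 20).

The three steps most likely to fail are steps 2, 4 and 5.

Step 2 (proposed new method). Risks: enolisation of 4 by the carbenoid, attack of the magnesium reagent on the enone, or migration of the CH2 instead of the quaternary carbon. The fallback uses known chemistry, sets out from 4 and comes back at 13, replacing steps 2 to 4. Compound 4 is added to LiCHBr2 (CH2Br2, lithium 2,2,6,6-tetramethylpiperidide, THF, −90 °C) and quenched cold with AcOH to give (1S,7aS)-1-(dibromomethyl)-1-hydroxy-4,7a-dimethyl-1,2,3,6,7,7a-hexahydro-5H-inden-5-one F1, whose tertiary carbinol serves as the masked ketone. NaBH4/CeCl3·7H2O in MeOH then reduces the enone to (1S,5S,7aS)-1-(dibromomethyl)-4,7a-dimethyl-2,3,5,6,7,7a-hexahydro-1H-indene-1,5-diol F2. NBSH/PPh3/DEAD transposes the allylic alcohol to the trans-fused olefin (1S,3aS,7aS)-1-(dibromomethyl)-4,7a-dimethyl-2,3,3a,6,7,7a-hexahydro-1H-inden-1-ol F3. With no enone left, n-BuLi (3 equiv, THF, −78 → 0 °C) effects the classical lithium β-oxido carbenoid ring enlargement, and aqueous work-up gives 13. This fallback cures the chemoselectivity risks but relies on the same preference for migration of the more substituted carbon.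

Step 4. Risks: slow Mitsunobu displacement at the allylic carbinol next to the methyl-bearing olefin carbon, or loss of stereospecificity. The fallback sets out from 8 and comes back at 12, replacing steps 3 and 4 up to the desilylation. Dissolving-metal reduction of 8 (Li, NH3/THF, t-BuOH, −78 °C) protonates the ring-fusion carbon to the trans-fused enolate, which is trapped with PhNTf2 as (4aS,8aR)-1,4a-dimethyl-6-[(triisopropylsilyl)oxy]-3,4,4a,7,8,8a-hexahydronaphthalen-2-yl trifluoromethanesulfonate F4. Formate reduction of the enol triflate (Pd(OAc)2, PPh3, Bu3N, HCO2H, DMF, 60 °C) gives 12, which is desilylated to 13 with HF·pyridine as in step 4.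

Step 5. Risks: proton transfer to acetone or retro-aldol of the lithium aldolate, or incomplete in situ mesylation of the tertiary alkoxide. The fallback sets out from 13 and comes back at 17. Kinetic silylation (LiN(iPr)2, TMSCl, THF, −78 °C) gives trimethyl{[(4aR,8aR)-5,8a-dimethyl-1,4,4a,7,8,8a-hexahydronaphthalen-2-yl]oxy}silane F5. Mukaiyama aldol addition to acetone (TiCl4, CH2Cl2, −78 °C) gives the isolable β-hydroxy ketone (4aR,8aR)-3-(2-hydroxypropan-2-yl)-5,8a-dimethyl-3,4,4a,7,8,8a-hexahydronaphthalen-2(1H)-one F6. Dehydration with Burgess reagent (benzene, 50 °C) or SOCl2/pyridine then gives 17.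

**Further compounds**
F1 | step 2 | (1S,7aS)-1-(dibromomethyl)-1-hydroxy-4,7a-dimethyl-1,2,3,6,7,7a-hexahydro-5H-inden-5-one | O=C1CC[C@]2(C)[C@](O)(C(Br)Br)CCC2=C1C
F2 | step 2 | (1S,5S,7aS)-1-(dibromomethyl)-4,7a-dimethyl-2,3,5,6,7,7a-hexahydro-1H-indene-1,5-diol | O[C@H]1CC[C@]2(C)[C@](O)(C(Br)Br)CCC2=C1C
F3 | step 2 | (1S,3aS,7aS)-1-(dibromomethyl)-4,7a-dimethyl-2,3,3a,6,7,7a-hexahydro-1H-inden-1-ol | CC1=CCC[C@]2(C)[C@](O)(C(Br)Br)CC[C@@H]12
F4 | step 4 | (4aS,8aR)-1,4a-dimethyl-6-[(triisopropylsilyl)oxy]-3,4,4a,7,8,8a-hexahydronaphthalen-2-yl trifluoromethanesulfonate | CC1=C(OS(=O)(=O)C(F)(F)F)CC[C@]2(C)C=C(O[Si](C(C)C)(C(C)C)C(C)C)CC[C@@H]12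
F5 | step 5 | trimethyl{[(4aR,8aR)-5,8a-dimethyl-1,4,4a,7,8,8a-hexahydronaphthalen-2-yl]oxy}silane | CC1=CCC[C@]2(C)CC(O[Si](C)(C)C)=CC[C@@H]12
F6 | step 5 | (4aR,8aR)-3-(2-hydroxypropan-2-yl)-5,8a-dimethyl-3,4,4a,7,8,8a-hexahydronaphthalen-2(1H)-one (epimers at C3) | CC1=CCC[C@]2(C)CC(=O)C(C(C)(C)O)C[C@@H]12
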